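Everything rests on the bond between C10, the methyl-bearing quaternary carbon flanked by the ring B ketone C6, and C7, the lactone carbinol carbon of ring C. This 1,2-relationship of ketone, quaternary carbon and former alkene carbon is what a vinyl shift in a bridgehead-oxygenated bicyclo[2.2.2]octene leaves behind. In one operation a sulfonic acid removes the C10 hydroxyl of isotwistenol 18 as water, C7 moves from C6 to C10, and the bridgehead methyl ether becomes the C6 carbonyl, contracting a six-membered ring to the cyclopentene of ring C and fixing C10. Precursor 18 holds all ten core carbons and comes from a Claisen/Diels–Alder cascade of an aryl allyl ether.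

Key step: step 13

Remarks on the chemistry (assumptions)
- Labels, kept from 13 to 35: C1 quaternary carbon carrying the one-carbon arm C13; C2 cyclopentanone carbonyl; C3 C(CH3)(OH); C4 CH; C5 CH2, later the enol carbon; C6 methoxy bridgehead, later ketone; C7 alkene carbon with the propanoate arm (C11 = CH(CH3), C12 = C=O), later lactone carbinol carbon; C8 alkene carbon with CH3, later lactone C–O carbon; C9 CH; C10 carbinol carbon, later the methyl-bearing quaternary carbon.
- Rings: ring A is C1–C2–C3–C4–C9, ring B is C1–C10–C6–C5–C4–C9, ring C is C1–C10–C7–C8–C9, ring D is the lactone.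
- Faces: exo on ring A means the face turned away from C5/C6/C10; exo on ring C means syn to C1, endo means syn to C5.
- C1 carries an allyl group through the key step as the masked arm C13. An acyl or ester group there would make the dienone of step 9 a labile triacylmethane and could not be reduced selectively later; the allyl group later becomes CH2OH, which directs the epoxidation, and then the sorbyl ketone.
- C11 is carried as a mixture of epimers from 7 to 25 (no descriptor in those SMILES) and is set in step 18, because its natural configuration is the kinetic, concave one in the lactone.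
- (E)-Crotylboronic acid pinacol ester, (S)-TRIP, (E)-crotonaldehyde and sorbic acid are taken as commercial.

Step 1
Reactants: 1 2-methoxy-4-methylphenol
Product: 2 triisopropyl(2-methoxy-4-methylphenoxy)silane
Conditions: i-Pr3SiCl, imidazole, DMF, rt
Reagents that add atoms: triisopropylsilyl chloride, CC(C)[Si](Cl)(C(C)C)C(C)C
Why: Imidazole-promoted O-silylation of the phenol (silyl ether formation) installs a bulky, poorly coordinating group that shields its own ortho position in the metalation that follows.

Step 2
Reactants: 2 triisopropyl(2-methoxy-4-methylphenoxy)silane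
Product: 4 (3-iodo-2-methoxy-4-methylphenoxy)triisopropylsilane, via aryllithium 3 (not isolated)
Conditions: n-BuLi, TMEDA, Et2O, 0 °C to rt; then I2, THF, −78 °C
Reagents that add atoms: iodine, II
Why: Directed ortho-metalation by the methoxy group, whose only free ortho position lies between OCH3 and CH3, followed by iodinolysis of the aryllithium, should place iodine at the future C7.

Step 3
Reactants: 4 (3-iodo-2-methoxy-4-methylphenoxy)triisopropylsilane; 5 methyl 2-bromopropanoate
Product: 7 methyl 2-{2-methoxy-6-methyl-3-[(triisopropylsilyl)oxy]phenyl}propanoate, via zinc enolate 6 (not isolated)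
Conditions: 5, Zn dust, Me3SiCl (cat.), THF, rt; then 4, Pd(dba)2 (cat.), P(t-Bu)3 (cat.), THF, 50 °C
Reagents that add atoms: none
Why: Negishi-type palladium-catalysed α-arylation of the Reformatsky reagent tolerates the ester and, with the bulky electron-rich phosphine, should couple the doubly ortho-substituted iodide; the new centre C11 forms as a racemate and is set only in step 18.

Step 4
Reactants: 7 methyl 2-{2-methoxy-6-methyl-3-[(triisopropylsilyl)oxy]phenyl}propanoate
Product: 8 methyl 2-(3-hydroxy-2-methoxy-6-methylphenyl)propanoate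
Conditions: Bu4NF, AcOH, THF, 0 °C
Reagents that add atoms: none
Why: Fluoride-induced cleavage of the aryl silyl ether (desilylation), buffered to spare the ester, frees the phenol needed for ortho-formylation.

Step 5
Reactants: 8 methyl 2-(3-hydroxy-2-methoxy-6-methylphenyl)propanoate
Product: 9 methyl 2-(4-formyl-3-hydroxy-2-methoxy-6-methylphenyl)propanoate
Conditions: MgCl2, Et3N, (CH2O)n, MeCN, 80 °C
Reagents that add atoms: paraformaldehyde (formaldehyde), C=O
Why: Magnesium phenoxide-mediated ortho-formylation (Casnati–Skattebøl type) is specific for the single free position ortho to the hydroxyl, the para position being blocked by CH3, and supplies the future C2.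

Step 6
Reactants: 9 methyl 2-(4-formyl-3-hydroxy-2-methoxy-6-methylphenyl)propanoate
Product: 10 methyl 2-[3-(allyloxy)-4-formyl-2-methoxy-6-methylphenyl]propanoate
Conditions: allyl bromide, K2CO3, DMF, 40 °C
Reagents that add atoms: allyl bromide, C=CCBr
Why: Williamson ether synthesis on the phenoxide, carbonate being too weak a base to alkylate the ester α-carbon.

Step 7
Reactants: 10 methyl 2-[3-(allyloxy)-4-formyl-2-methoxy-6-methylphenyl]propanoate
Product: 11 methyl 2-{3-(allyloxy)-4-[(1S,2S)-1-hydroxy-2-methylbut-3-en-1-yl]-2-methoxy-6-methylphenyl}propanoate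
Conditions: (E)-crotyl-B(pin), (S)-TRIP (5 mol %), toluene, −30 °C; aqueous work-up
Reagents that add atoms: (E)-crotylboronic acid pinacol ester, C/C=C/CB1OC(C)(C)C(C)(C)O1
Why: Chiral phosphoric acid-catalysed crotylboration through a closed six-membered chair transition state turns the E geometry into the anti relationship of the future C2 and C3, and the (S)-catalyst is the antipode expected to attack the aldehyde face that gives the 1S carbinol (its mirror image would serve if the sense proved opposite).

Step 8
Reactants: 11 methyl 2-{3-(allyloxy)-4-[(1S,2S)-1-hydroxy-2-methylbut-3-en-1-yl]-2-methoxy-6-methylphenyl}propanoate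
Product: 12 triethylsilyl ether of 11
Conditions: Et3SiOTf, 2,6-lutidine, CH2Cl2, −78 °C
Reagents that add atoms: triethylsilyl triflate, CC[Si](CC)(CC)OS(=O)(=O)C(F)(F)F
Why: Silylation of the hindered secondary alcohol with a silyl triflate masks the hydroxyl, which would otherwise allow retro-aldol rearomatisation of the β-hydroxy dienone formed in step 9.

Step 9
Reactants: 12 triethylsilyl ether of 11
Product: 15 isotwistenone alcohol (C10 ketone, C2–OH exo, C3–CH3 exo, C1 allyl), via dienone 13 (not isolated), via silyl ether 14 (not isolated)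
Conditions: 1,2-dichlorobenzene, BHT (cat.), 185 °C, sealed tube; then HF·pyridine, THF, 0 °C
Reagents that add atoms: none
Why: Aromatic Claisen rearrangement to the tether-bearing ortho carbon gives 2,4-cyclohexadienone 13, which is trapped by intramolecular Diels–Alder reaction with the tethered vinyl group (C4 to C9, C5 to C6); because the sigmatropic step is reversible the C1 configuration is decided at the cycloaddition, where the (1S,2S) tether can keep both its silyloxy and methyl groups on the exo face of ring A and avoid allylic strain only in the diastereomer shown, and fluoride then frees the C2 alcohol.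

Step 10
Reactants: 15 isotwistenone alcohol
Product: 16 isotwistene-2,10-dione (C3–H endo, C3–CH3 exo)
Conditions: Dess–Martin periodinane, CH2Cl2, rt
Reagents that add atoms: none
Why: Dess–Martin oxidation of the only hydroxyl gives the C2 ketone under neutral conditions, leaving the non-enolisable 1,3-diketone at C1 intact.

Step 11
Reactants: 16 isotwistene-2,10-dione
Product: 17 α-ketol (C3–OH exo, C3–CH3 endo, C2 and C10 ketones)
Conditions: Cs2CO3 (cat.), P(OEt)3, O2 (1 atm), DMSO, rt
Reagents that add atoms: dioxygen, O=O
Why: Base-mediated enolate autoxidation with in situ phosphite reduction of the hydroperoxide acts at C3, the only enolisable position of either ketone, while the weak non-nucleophilic base leaves the less acidic ester α-carbon and the diketone alone, and dioxygen should attack the enolate from the exo face of ring A.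

Step 12
Reactants: 17 α-ketol
Product: 18 isotwistenol (C10 tertiary alcohol, OH syn to the C4–C5 bridge, CH3 syn to the C7=C8 bridge)
Conditions: MeMgBr (3 equiv), THF, −78 °C; NH4Cl quench at −78 °C
Reagents that add atoms: methylmagnesium bromide, C[Mg]Br
Why: Grignard addition to the chelation-activated α-methoxy ketone C10, the C2 ketone being shielded by two fully substituted neighbours and its adjacent magnesium alkoxide, should occur from the side of the C7=C8 bridge, which lacks the inward C–H bond of the C4–C5 bridge, and the cold quench avoids retro-aldol cleavage of the aldolate.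

Step 13
Reactants: 18 isotwistenol
Product: 19 bicyclo[3.2.1]octenone (C6 ketone, C10 quaternary and bonded to C1, C6 and C7, cyclopentene C7=C8)
Conditions: p-TsOH·H2O (0.2 equiv), wet toluene, 60 °C
Reagents that add atoms: water, O
Why: Protonation of the tertiary C10 hydroxyl and departure of water are assisted from the rear by the C7=C8 π bond, C7 moves from C6 to C10 through a bridged cation, and the oxygen lone pair on C6 takes up the charge as an oxocarbenium ion that wet acid hydrolyses to the ketone and methanol. The closest known reaction is the acid-mediated semipinacol (Wagner–Meerwein) rearrangement of 1-methoxybicyclo[2.2.2]oct-5-en-2-ols to bicyclo[3.2.1]oct-6-en-2-ones. No ring is closed by cyclisation: ring C (C1–C10–C7–C8–C9) arises by contraction of the six-membered ring C1–C10–C6–C7–C8–C9 in a 1,2-shift, while ring B (C1–C10–C6–C5–C4–C9) keeps its size. The only new stereocentre, C10, is dictated by the cage, because C7 can reach C10 only on the face it already flanks, opposite the departing oxygen. The step needs migration of the vinyl bridge in preference to the C5 methylene bridge, and this is secured by the C10 hydroxyl standing syn to C5 and anti-periplanar to the C6–C7 bond (step 12), by π participation and by the methoxy push. The α-ketol, the ester and the allyl group are not expected to react with a catalytic sulfonic acid at 60 °C.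

Step 14
Reactants: 19 bicyclo[3.2.1]octenone
Product: 20 (E)-propenyl compound (C13=CH–CH3 on C1)
Conditions: RuHCl(CO)(PPh3)3 (cat.), toluene, 80 °C
Reagents that add atoms: none
Why: Ruthenium hydride-catalysed alkene isomerisation (hydrometalation/β-hydride elimination) moves the terminal double bond to the one internal position available next to the quaternary carbon, and the tetrasubstituted ring alkene cannot migrate.

Step 15
Reactants: 20 (E)-propenyl compound
Product: 22 C13 aldehyde, via diol 21 (not isolated)
Conditions: OsO4 (cat.), NMO, acetone/H2O, rt; then NaIO4, pH 7 buffer, 0 °C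
Reagents that add atoms: OsO4, O=[Os](=O)(=O)=O; N-methylmorpholine N-oxide, C[N+]1([O-])CCOCC1
Why: Lemieux–Johnson-type sequence of catalytic dihydroxylation and periodate glycol cleavage, in which OsO4 spares the shielded tetrasubstituted C7=C8 bond and brief neutral periodate should cleave the glycol far faster than the hindered tertiary α-ketol.

Step 16
Reactants: 22 C13 aldehyde
Product: 23 C13 primary alcohol
Conditions: NaBH4, MeOH/CH2Cl2, −78 °C
Reagents that add atoms: none
Why: Chemoselective borohydride reduction of the aldehyde at low temperature, the C6 ketone (one quaternary neighbour) and the C2 ketone (two) being much slower.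

Step 17
Reactants: 23 C13 primary alcohol
Product: 25 hydroxy lactone (C7–OH exo, lactone oxygen on C8 endo, C11 epimers), via epoxide 24 (not isolated)
Conditions: VO(acac)2 (cat.), t-BuOOH, CH2Cl2, rt; then camphorsulfonic acid (cat.), wet CH2Cl2, rt
Reagents that add atoms: tert-butyl hydroperoxide, CC(C)(C)OO; water, O
Why: Hydroxyl-directed epoxidation by the vanadium alkyl peroxide bound to the C13 alcohol, which sits over the exo face of C7=C8, is followed by acid-induced opening of the epoxide at tertiary C8 by the ester carbonyl oxygen with inversion (neighbouring-group participation, γ-lactone formation with loss of methanol).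

Step 18
Reactants: 25 hydroxy lactone (C11 epimers)
Product: 27 hydroxy lactone with C11–CH3 on the concave face, via pentalithium enolate 26 (not isolated)
Conditions: LiN(i-Pr)2 (6 equiv), THF, −78 °C; then AcOH, THF, −78 °C
Reagents that add atoms: none
Why: Enolate formation and kinetic protonation, in which the lactone enolate (formed beside three alkoxides and the stereochemically harmless C5 enolate) should take its proton on the open face turned away from C6 and the C10 methyl, which forces the C11 methyl onto the concave face as in the target and converges both epimers.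

Step 19
Reactants: 27 hydroxy lactone
Product: 28 C13 aldehyde of the lactone series
Conditions: Dess–Martin periodinane, CH2Cl2, 0 °C
Reagents that add atoms: none
Why: Dess–Martin oxidation converts the primary alcohol into the aldehyde under neutral conditions that cannot oxidise the tertiary alcohols or epimerise C11.

Step 20
Reactants: 29 (E)-crotonaldehyde
Product: 30 (1E,3E)-1-iodopenta-1,3-diene
Conditions: CHI3, CrCl2, THF, 0 °C
Reagents that add atoms: iodoform, IC(I)I
Why: Takai olefination of the enal with the chromium carbenoid from iodoform should give the E-iodoalkene.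

Step 21
Reactants: 28 C13 aldehyde; 30 (1E,3E)-1-iodopenta-1,3-diene
Product: 31 dienyl carbinol (C13 epimers)
Conditions: CrCl2, NiCl2 (cat.), DMSO, rt
Reagents that add atoms: none
Why: Nozaki–Hiyama–Kishi coupling, in which the alkenylchromium reagent adds to the aldehyde only and leaves ketones, lactone and free hydroxyls untouched; the new carbinol centre is removed in step 22.

Step 22
Reactants: 31 dienyl carbinol
Product: 32 sorbyl ketone at C1
Conditions: MnO2, CH2Cl2, rt
Reagents that add atoms: none
Why: Allylic oxidation with MnO2 is selective for the dienylic secondary alcohol and gives the (2E,4E)-dienone.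

Step 23
Reactants: 32 sorbyl ketone at C1; 33 sorbic acid
Product: 35 CNP0231466.1, via sorbyl chloride 34 (not isolated)
Conditions: 33, (COCl)2, DMF (cat.), CH2Cl2, 0 °C, evaporate; then 32, MgBr2·OEt2, i-Pr2NEt, CH2Cl2, rt
Reagents that add atoms: none
Why: Soft enolisation with MgBr2 and a tertiary amine followed by C-acylation (Claisen-type) acts at C5, the only α-CH2 of the C6 ketone, and the magnesium chelate of the β-diketone should collapse on work-up to the hydrogen-bonded exocyclic enol of the target without touching C11.

Compound list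
1 | 2-methoxy-4-methylphenol | Cc1ccc(O)c(OC)c1 | starting material
2 | triisopropyl(2-methoxy-4-methylphenoxy)silane | Cc1ccc(O[Si](C(C)C)(C(C)C)C(C)C)c(OC)c1 | intermediate
3 | {2-methoxy-6-methyl-3-[(triisopropylsilyl)oxy]phenyl}lithium (not isolated) | [Li]c1c(C)ccc(O[Si](C(C)C)(C(C)C)C(C)C)c1OC | intermediate
4 | (3-iodo-2-methoxy-4-methylphenoxy)triisopropylsilane | Cc1ccc(O[Si](C(C)C)(C(C)C)C(C)C)c(OC)c1I | intermediate
5 | methyl 2-bromopropanoate (racemic) | CC(Br)C(=O)OC | starting material
6 | bromo(1-methoxy-1-oxopropan-2-yl)zinc (not isolated) | COC(=O)C(C)[Zn]Br | intermediate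
7 | methyl 2-{2-methoxy-6-methyl-3-[(triisopropylsilyl)oxy]phenyl}propanoate (racemic) | COC(=O)C(C)c1c(C)ccc(O[Si](C(C)C)(C(C)C)C(C)C)c1OC | intermediate
8 | methyl 2-(3-hydroxy-2-methoxy-6-methylphenyl)propanoate | COC(=O)C(C)c1c(C)ccc(O)c1OC | intermediate
9 | methyl 2-(4-formyl-3-hydroxy-2-methoxy-6-methylphenyl)propanoate | COC(=O)C(C)c1c(C)cc(C=O)c(O)c1OC | intermediate
10 | methyl 2-[3-(allyloxy)-4-formyl-2-methoxy-6-methylphenyl]propanoate | COC(=O)C(C)c1c(C)cc(C=O)c(OCC=C)c1OC | intermediate
11 | methyl 2-{3-(allyloxy)-4-[(1S,2S)-1-hydroxy-2-methylbut-3-en-1-yl]-2-methoxy-6-methylphenyl}propanoate (C11 epimers) | COC(=O)C(C)c1c(C)cc([C@@H](O)[C@@H](C)C=C)c(OCC=C)c1OC | intermediate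
12 | methyl 2-{3-(allyloxy)-2-methoxy-6-methyl-4-[(1S,2S)-2-methyl-1-(triethylsilyloxy)but-3-en-1-yl]phenyl}propanoate | COC(=O)C(C)c1c(C)cc([C@@H](O[Si](CC)(CC)CC)[C@@H](C)C=C)c(OCC=C)c1OC | intermediate
13 | (6S)-6-allyl-2-methoxy-3-(1-methoxy-1-oxopropan-2-yl)-4-methyl-6-[(1S,2S)-2-methyl-1-(triethylsilyloxy)but-3-en-1-yl]cyclohexa-2,4-dien-1-one (not isolated) | C=CC[C@@]1([C@@H](O[Si](CC)(CC)CC)[C@@H](C)C=C)C=C(C)C(C(C)C(=O)OC)=C(OC)C1=O | intermediate
14 | Diels–Alder adduct, isotwistenone: C10 ketone, C1 allyl, C2 exo-OSiEt3, C3 exo-CH3, C6 OCH3, C7 CH(CH3)CO2CH3, C8 CH3 (not isolated) | C=CC[C@]12[C@@H](O[Si](CC)(CC)CC)[C@@H](C)[C@@H]3C[C@@](OC)(C(C(C)C(=O)OC)=C(C)[C@@H]32)C1=O | intermediate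
15 | isotwistenone alcohol: as 14 with free exo C2–OH | C=CC[C@]12[C@@H](O)[C@@H](C)[C@@H]3C[C@@](OC)(C(C(C)C(=O)OC)=C(C)[C@@H]32)C1=O | intermediate
16 | isotwistene-2,10-dione: C2 and C10 ketones, C3–H endo, C3–CH3 exo | C=CC[C@]12C(=O)[C@@H](C)[C@@H]3C[C@@](OC)(C(C(C)C(=O)OC)=C(C)[C@@H]32)C1=O | intermediate
17 | α-ketol: C3–OH exo and C3–CH3 endo, C2 and C10 ketones | C=CC[C@]12C(=O)[C@@](C)(O)[C@@H]3C[C@@](OC)(C(C(C)C(=O)OC)=C(C)[C@@H]32)C1=O | intermediate
18 | isotwistenol, key-step precursor: C10(CH3)(OH) with OH syn to the C4–C5 bridge, C6 OCH3 bridgehead, C2 ketone, C3 exo-OH, C1 allyl, C7 CH(CH3)CO2CH3, C8 CH3 | C=CC[C@]12C(=O)[C@@](C)(O)[C@@H]3C[C@@](OC)(C(C(C)C(=O)OC)=C(C)[C@@H]32)[C@]1(C)O | intermediate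
19 | bicyclo[3.2.1]octenone, key-step product: C6 ketone, C10 quaternary with CH3, cyclopentene C7=C8, C2 ketone, C3 exo-OH, C1 allyl | C=CC[C@]12C(=O)[C@@](C)(O)[C@@H]3CC(=O)[C@@]1(C)C(C(C)C(=O)OC)=C(C)[C@@H]32 | intermediate
20 | (E)-prop-1-enyl compound: as 19 with C1–CH=CH–CH3 | C/C=C/[C@]12C(=O)[C@@](C)(O)[C@@H]3CC(=O)[C@@]1(C)C(C(C)C(=O)OC)=C(C)[C@@H]32 | intermediate
21 | glycol: as 19 with C1–CH(OH)–CH(OH)CH3, diastereomers (not isolated) | CC(O)C(O)[C@]12C(=O)[C@@](C)(O)[C@@H]3CC(=O)[C@@]1(C)C(C(C)C(=O)OC)=C(C)[C@@H]32 | intermediate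
22 | C13 aldehyde: as 19 with C1–CHO | O=C[C@]12C(=O)[C@@](C)(O)[C@@H]3CC(=O)[C@@]1(C)C(C(C)C(=O)OC)=C(C)[C@@H]32 | intermediate
23 | C13 alcohol: as 19 with C1–CH2OH | OC[C@]12C(=O)[C@@](C)(O)[C@@H]3CC(=O)[C@@]1(C)C(C(C)C(=O)OC)=C(C)[C@@H]32 | intermediate
24 | exo 7,8-epoxide of 23, epoxide oxygen syn to C1 (not isolated) | OC[C@]12C(=O)[C@@](C)(O)[C@@H]3CC(=O)[C@@]1(C)[C@]4(C(C)C(=O)OC)O[C@]4(C)[C@@H]32 | intermediate
25 | hydroxy lactone: C7–OH exo, ring D C12(=O)–O–C8 on the endo face, C11 epimers | OC[C@]12C(=O)[C@@](C)(O)[C@@H]3CC(=O)[C@@]1(C)[C@@]1(O)C(C)C(=O)O[C@@]1(C)[C@@H]32 | intermediate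
26 | pentalithium salt of 25: three alkoxides, C5=C6 enolate, lactone enolate (not isolated) | [Li+].[Li+].[Li+].[Li+].[Li+].[O-]C[C@]12C(=O)[C@@](C)([O-])[C@@H]3C=C([O-])[C@@]1(C)[C@@]1([O-])C(C)=C([O-])O[C@@]1(C)[C@@H]32 | intermediate
27 | hydroxy lactone, single epimer: C11–CH3 on the concave face (toward C6 and the C10 methyl) | OC[C@]12C(=O)[C@@](C)(O)[C@@H]3CC(=O)[C@@]1(C)[C@@]1(O)[C@@H](C)C(=O)O[C@@]1(C)[C@@H]32 | intermediate
28 | C13 aldehyde of the lactone series | O=C[C@]12C(=O)[C@@](C)(O)[C@@H]3CC(=O)[C@@]1(C)[C@@]1(O)[C@@H](C)C(=O)O[C@@]1(C)[C@@H]32 | intermediate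
29 | (E)-crotonaldehyde | C/C=C/C=O | starting material
30 | (1E,3E)-1-iodopenta-1,3-diene | C/C=C/C=C/I | intermediate
31 | dienyl carbinol: C1–CH(OH)–(1E,3E)-penta-1,3-dienyl, C13 epimers | C/C=C/C=C/C(O)[C@]12C(=O)[C@@](C)(O)[C@@H]3CC(=O)[C@@]1(C)[C@@]1(O)[C@@H](C)C(=O)O[C@@]1(C)[C@@H]32 | intermediate
32 | sorbyl ketone: C1–C(=O)–(1E,3E)-penta-1,3-dienyl, C5 still CH2 | C/C=C/C=C/C(=O)[C@]12C(=O)[C@@](C)(O)[C@@H]3CC(=O)[C@@]1(C)[C@@]1(O)[C@@H](C)C(=O)O[C@@]1(C)[C@@H]32 | intermediate
33 | sorbic acid, (2E,4E)-hexa-2,4-dienoic acid | C/C=C/C=C/C(=O)O | starting material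
34 | (2E,4E)-hexa-2,4-dienoyl chloride (not isolated) | C/C=C/C=C/C(=O)Cl | intermediate
35 | CNP0231466.1 | C/C=C/C=C/C(=O)[C@]12C(=O)[C@@](C)(O)[C@@H]3\C(=C(O)/C=C/C=C/C)C(=O)[C@@]1(C)[C@@]1(O)[C@@H](C)C(=O)O[C@@]1(C)[C@@H]32 | target

Total step count: 23. Longest linear sequence: 22 steps (steps 1–19 and 21–23, from 2-methoxy-4-methylphenol); step 20 is a one-step side branch.

Steps most likely to fail

Step 13. What may go wrong: if step 12 delivers the methyl group from the wrong face, the C10 hydroxyl stands anti to the C5 bridge and the methylene bridge migrates instead; ionisation may also end in elimination or retro-aldol opening of the C1–C10 bond. The fallback removes the dependence on the carbinol configuration. It sets out from 17: Takai–Lombardo methylenation of the C10 ketone (Zn, CH2Br2, TiCl4, THF/CH2Cl2, 0 °C) should give the 10-methylidene compound F1, the hindered C2 ketone and the ester being left alone. Protonation of the exocyclic alkene (CF3CO2H, wet CH2Cl2, 0 °C) generates the same tertiary C10 cation from a planar precursor, so only π participation and the methoxy group steer the shift, and the route is rejoined at 19.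

Step 9. What may go wrong: at 185 °C the dienone may be drained by Cope migration of the allyl group to the methyl-bearing para carbon or by dimerisation before it cyclises, or the two C1 epimers may cyclise with poor discrimination. The fallback replaces the sigmatropic dearomatisation by an ionic one. It sets out from 12: deallylation (Pd(PPh3)4 cat., morpholine, THF, rt) gives the phenol F2. Its lithium phenoxide (LiN(SiMe3)2, toluene, 0 °C) is C-allylated at the substituted ortho carbon with allyl bromide in the non-polar medium, which forms dienone 13 at low temperature. Warming to 110 °C then closes the Diels–Alder adduct 14, where the route is rejoined (desilylation to 15 as in step 9); any O-allylated material is 12 and can be recycled.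

Step 18. What may go wrong: incomplete enolisation of the polyanion, or proton delivery to both faces of the lactone enolate, leaving the unnatural, more stable C11 epimer. The fallback sets C11 by hydrogenation. It sets out from 25: per-silylation (Me3SiOTf, Et3N, CH2Cl2, 0 °C) masks the three hydroxyls and the C6 ketone as its enol ether, giving F3. Selective lactone enolisation (LiN(i-Pr)2, THF, −78 °C), trapping with PhSeBr and acidic methanol work-up give the α-phenylselanyl lactone F4. Oxidation (H2O2, pyridine, CH2Cl2, 0 °C) and syn-elimination, possible only toward the methyl group, give the α-methylene lactone F5. Hydrogenation with [Ir(cod)(PCy3)(py)]PF6 (H2, CH2Cl2), directed by the adjacent exo C7 hydroxyl, should add hydrogen on the open face and rejoin the route at 27.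

Further compounds
F1 | step 13 | 10-methylidene analogue of 17 (C10=CH2, C6 OCH3, C2 ketone, C3 exo-OH, C1 allyl) | C=CC[C@]12C(=O)[C@@](C)(O)[C@@H]3C[C@@](OC)(C(C(C)C(=O)OC)=C(C)[C@@H]32)C1=C
F2 | step 9 | methyl 2-{3-hydroxy-2-methoxy-6-methyl-4-[(1S,2S)-2-methyl-1-(triethylsilyloxy)but-3-en-1-yl]phenyl}propanoate | COC(=O)C(C)c1c(C)cc([C@@H](O[Si](CC)(CC)CC)[C@@H](C)C=C)c(O)c1OC
F3 | step 18 | tris(trimethylsilyl) ether and C5=C6 trimethylsilyl enol ether of 25 | C[Si](C)(C)OC[C@]12C(=O)[C@@](C)(O[Si](C)(C)C)[C@@H]3C=C(O[Si](C)(C)C)[C@@]1(C)[C@@]1(O[Si](C)(C)C)C(C)C(=O)O[C@@]1(C)[C@@H]32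
F4 | step 18 | 11-(phenylselanyl) lactone (C11 epimers) | OC[C@]12C(=O)[C@@](C)(O)[C@@H]3CC(=O)[C@@]1(C)[C@@]1(O)C(C)([Se]c4ccccc4)C(=O)O[C@@]1(C)[C@@H]32
F5 | step 18 | 11-methylidene lactone | OC[C@]12C(=O)[C@@](C)(O)[C@@H]3CC(=O)[C@@]1(C)[C@@]1(O)C(=C)C(=O)O[C@@]1(C)[C@@H]32
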